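The data were generated by integration with made-up constants, and the scatter is random.

- The counting comes first: the runs so far read as substrate taking one reagent to give target, and target taking one more to give over-reaction product. The flasks and the questions stand below.

| flask | substrate | reagent | remark | time |
|---|---|---|---|---|
| east | 0.30 M | 0.45 M | run made earlier |  |
| south-east | 0.30 M | 1.8 M | run made earlier |  |
| Tuesday's | 0.30 M | 0.900 M |  | 8.0 h |
| Friday's | 0.30 M | 0.900 M |  | 10 h |
| Sunday's | 0.30 M | 0.900 M |  | 12 h |

- east (time / h: substrate / %, target / %, over-reaction product / %): 0.417: 21.7, 72.5, 5.1; 0.667: 15.0, 76.4, 8.9; 0.833: 12.1, 77.4, 11.7; 1.33: 7.9, 76.4, 15.7; 2.00: 5.4, 73.9, 21.0; 3.00: 4.3, 68.8, 27.1; 5.00: 2.0, 62.7, 35.7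
- south-east (time / h: substrate / %, target / %, over-reaction product / %): 0.667: 0.2, 43.2, 56.2; 1.33: 0, 19.1, 80.3; 2.00: 0.1, 8.7, 90.9; 3.00: 0.1, 1.9, 97.3; 4.00: 0.4, 0.8, 99.1; 5.00: 0, 0.5, 99.8

(standard deviation of a reading: 0.3 percentage points)

- which of these there is most of at the end, counted by the substrate in it, Tuesday's (substrate / over-reaction product / target)
- which of these there is most of at the end, counted by the substrate in it, Friday's (substrate / over-reaction product / target)
- which of these there is most of at the end, counted by the substrate in it, Sunday's (substrate / over-reaction product / target)
- how much there is at the end of the one of these that leads, in percent of the substrate charged: Tuesday's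
- how much there is at the end of the one of these that leads, in percent of the substrate charged: Friday's
- how much there is at the end of the one of these that leads, in percent of the substrate charged: Sunday's

- the earlier runs were read with a standard deviation of 0.3 percentage points

- Main step alone: the east run, at half the reagent of the new flasks, has 21.7 % substrate left at 0.417 h. So this reckoning takes substrate as turned into target at the start, which leaves 0.600 M of reagent in each new flask and 100 % target.
- Reagent taken away by the second step would come next, so the charge gives one more number: c_reagent minus twice c_substrate, both as charged, is 0.300 M. This reagent remaining after both steps is the surplus. On this counting, with both steps taking one reagent each, a positive surplus means that reagent outlasts target, and a negative one that reagent ends first with target remaining.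
- Second step added: the south-east run, with its surplus of 1.20 M, falls from 43.2 % target at 0.667 h to 8.7 % at 2.00 h. Read with that run's reagent loss counted, by the ratio of the next point, this gives a constant of 0.951 M⁻¹ h⁻¹. With reagent held at 0.600 M, this reckoning puts Tuesday's target at 1.04 % at 8.0 h.
- Reagent loss added: with substrate counted as turned, c_reagent equals c_target plus the surplus, so the rate per target sinks from 0.571 h⁻¹ towards a pseudo-first-order 0.285 h⁻¹. The ratio c_target/c_reagent starts at 0.500 and shrinks exponentially at that lower rate. This gives target 5.37 % on Tuesday's, 2.97 % on Friday's and 1.66 % on Sunday's. Over-reaction product then stands at 94.6 %, 97.0 % and 98.3 %.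
- The forecast gave 94.5 %, 97 % and 98.3 % of over-reaction product for Tuesday's, Friday's and Sunday's, with the words “Over-reaction product leads in all three runs”.
- Tuesday's, Friday's and Sunday's flasks give over-reaction product in the lead at 94.4 %, 96.9 % and 98.3 %, with target at 5.47 %, 3.02 % and 1.69 %. Tuesday's reagent stands at 35.2 % of its charge at 8.00 h and 33.3 % at 80.0 h, and its surplus is 33.3 % of that charge.

    substrate + reagent → target, rate k1*[substrate]^1.5*[reagent] (k = 37.0 M⁻¹·⁵ h⁻¹)
    reagent + target → over-reaction product (k = 0.960 M⁻¹ h⁻¹)

- A neighbour of Friday's flask, charged with 0.51 M of substrate and the same reagent, has a surplus of −0.120 M, which is negative. Once its substrate is counted as turned, it keeps 0.390 M of reagent, which on this counting can turn 76.5 % of its substrate into over-reaction product and leaves 23.5 % as target at that point. At 10.0 h this flask holds 69.2 % over-reaction product and 30.6 % target, with 4.3 % of its reagent charge left.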